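**Retrosynthetic overview**

1. Locants (cycloocta[c]furan-1(3H)-one numbering of the core): C1 lactone C=O, O2, C3 (OCH2), C3a=C9a butenolide alkene, C4/C5 cyclopropane carbons, C6 (CHMe), C7 (CH2), C8 (CHOAc), C9 (CH bearing the 6-methylhept-5-en-2-yl chain).
2. Late stage: acetate from the C8 alcohol; cyclopropane by sulfoxonium-ylide 1,6-addition to the C5=C4–C3a=C9a–C1=O dienyl lactone; C4=C5 by ring-closing metathesis; the C3a vinyl group by Stille coupling of a tetronate triflate.
3. Key disconnection: C6–C7 and C8–C9 together. The C7–C8 unit is a vinyl group on boron; in one step C7 attacks an iridium π-crotyl (giving C6 with its vinyl group, the later C5) while C9 migrates from boron to C8. The C8–B bond is temporary and becomes the C8–O bond.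
4. Enabling feature: C8 is the only oxygenated carbon of the eight-membered ring and lies between two methine stereocentres (C9, and C6 across C7), and C6 is allylic to C5. So C6–C5 is the branched end of a crotyl electrophile, C8 the carbon that keeps boron, and C9 (β to the lactone carbonyl C1) a β-boryl ester carbon made from (R)-β-citronellene, an acrylate and B2pin2.
5. Ring order: temporary γ-lactone (O on C8 to C1) → butenolide (translactonization to a tetronic acid) → eight-membered ring (metathesis) → cyclopropane.

Key step: step 4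

Assumption: vinyllithium is used as a titrated THF stock solution (from tetravinylstannane and methyllithium), and the ligand enantiomers in steps 2 and 4 are those that give the configurations drawn.

**Step 1**
Reactants: 1 (3R)-3,7-dimethylocta-1,6-diene ((R)-β-citronellene); 2 tert-butyl acrylate
Product: 3 tert-butyl (2E,4R)-4,8-dimethylnona-2,7-dienoate
Conditions: Hoveyda–Grubbs second-generation catalyst (2 mol%), 2 (3 equiv), CH2Cl2, 40 °C
Reagents that add atoms: none
Why: Olefin cross-metathesis of the monosubstituted alkene of 1 with the acrylate should give the E-enoate, because the trisubstituted alkene reacts much more slowly; the C4 stereocentre from 1 is not touched.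

**Step 2**
Reactants: 3
Product: 4 tert-butyl (3R,4R)-4,8-dimethyl-3-(4,4,5,5-tetramethyl-1,3,2-dioxaborolan-2-yl)non-7-enoate
Conditions: CuCl (3 mol%), NaOtBu (6 mol%), Josiphos-type bisphosphine (3 mol%), B2pin2 (1.1 equiv), MeOH (2 equiv), THF, rt
Reagents that add atoms: bis(pinacolato)diboron, CC1(C)OB(OC1(C)C)B1OC(C)(C)C(C)(C)O1
Why: Copper-catalysed asymmetric conjugate borylation (β-boration): the ligated copper–boryl adds to C3 and methanol protonates the copper enolate; the new C3–B centre (the later C9) is set by the chiral ligand, which should override the adjacent C4 centre.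

**Step 3**
Reactants: 5 (2E)-but-2-en-1-ol (commercial crotyl alcohol, predominantly E)
Product: 6 (2E)-but-2-en-1-yl methyl carbonate
Conditions: ClCO2Me, pyridine, CH2Cl2, 0 °C
Reagents that add atoms: methyl chloroformate, COC(=O)Cl
Why: O-Acylation of the primary allylic alcohol gives the carbonate leaving group needed for iridium allyl formation; no stereocentre is formed.

**Step 4**
Reactants: 4 tert-butyl (3R,4R)-4,8-dimethyl-3-(pinacolboryl)non-7-enoate; 6 (2E)-but-2-en-1-yl methyl carbonate
Product: 8 tert-butyl (3S,4R,6R)-6-methyl-3-[(2R)-6-methylhept-5-en-2-yl]-4-(4,4,5,5-tetramethyl-1,3,2-dioxaborolan-2-yl)oct-7-enoate, via lithium vinylboronate complex 7 (not isolated)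
Conditions: vinyllithium (1.05 equiv), THF, −78 to 0 °C; then 6 (1.3 equiv), [Ir(cod)Cl]2 (2.5 mol%), BINOL-derived bis(1-phenylethyl)amine phosphoramidite (5 mol%, amine-activated), THF, rt
Reagents that add atoms: vinyllithium, [Li]C=C
Why: Vinyllithium adds to the secondary boronic ester to give the tetracoordinate boronate 7, whose vinyl CH2 terminus (the later C7) attacks the substituted terminus of the cationic crotyl complex of trivalent iridium formed from 6, while the C9 alkyl group shifts from boron to the adjacent carbon anti-periplanar to the incoming electrophile (1,2-metalate rearrangement), so the C6–C7 and C8–C9 bonds form in the same event. The closest known reaction type is the iridium-catalysed enantioselective allylation of alkenyl boronate complexes with concomitant 1,2-boronate rearrangement (conjunctive three-component coupling), which gives secondary boronic esters with 1,3-related stereocentres. No ring is closed here; the step assembles the whole C5–C9a carbon chain of the eight-membered ring and leaves the C5 vinyl group and the ester that the later ring closures need. C9 migrates with retention (configuration from step 2), C6 is set by the chiral phosphoramidite–iridium allyl complex through branched attack, and C8 is set by the face of the vinyl group that this complex engages, tied to C6 by the anti addition–migration geometry and to be matched with the resident C9 centre. The step needs branched over linear attack on the crotyl unit, which the iridium catalyst secures, and complexation of boron by vinyllithium in the presence of the ester, which the tert-butyl group and −78 °C secure. The C8–B bond is a temporary element and is turned into the C8–O bond in step 5.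

**Step 5**
Reactants: 8
Product: 10 (4R,5R)-5-[(2R)-2-methylbut-3-en-1-yl]-4-[(2R)-6-methylhept-5-en-2-yl]oxolan-2-one, via hydroxy ester 9 (not isolated)
Conditions: NaBO3·4H2O, THF/H2O, rt; then CSA (10 mol%), CH2Cl2, rt to 40 °C
Reagents that add atoms: sodium perborate, [Na+].[O-]OB=O
Why: Perborate oxidation converts the C–B bond into C–O with retention, and the γ-hydroxy tert-butyl ester then lactonizes under acid catalysis to the trans-4,5-disubstituted γ-lactone; no stereocentre changes.

**Step 6**
Reactants: 10; 11 2-{[tert-butyl(dimethyl)silyl]oxy}-N-methoxy-N-methylacetamide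
Product: 12 (4S,5R)-3-({[tert-butyl(dimethyl)silyl]oxy}acetyl)-5-[(2R)-2-methylbut-3-en-1-yl]-4-[(2R)-6-methylhept-5-en-2-yl]oxolan-2-one (C3 epimers and enol form)
Conditions: LDA (1.1 equiv), THF, −78 °C; then 11 (1.3 equiv), −78 to −20 °C; aq NH4Cl
Reagents that add atoms: none
Why: C-Acylation of the lactone lithium enolate by the N-methoxy-N-methyl amide (crossed Claisen-type acylation through a stable chelated tetrahedral adduct) attaches the future C3a and C3 to the future C9a; the new α-centre is labile and is destroyed in the next step.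

**Step 7**
Reactants: 12
Product: 14 4-hydroxy-3-[(3R,5R,6S,7R)-5-hydroxy-3,7,11-trimethyldodeca-1,10-dien-6-yl]furan-2(5H)-one, via hydroxyacetyl lactone 13 (not isolated)
Conditions: TBAF (1.2 equiv), THF, 0 °C to rt; 1 M HCl work-up
Reagents that add atoms: none
Why: Fluoride desilylation releases an alkoxide that attacks the lactone carbonyl (5-exo-trig translactonization, as in the cyclization of 4-hydroxy-3-oxo esters to tetronic acids) and frees the C8 hydroxyl; the strongly acidic, enolized tetronate is the thermodynamic sink and no sp3 stereocentre is affected.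

**Step 8**
Reactants: 14
Product: 15 4-[(3R,5R,6S,7R)-5-hydroxy-3,7,11-trimethyldodeca-1,10-dien-6-yl]-5-oxo-2,5-dihydrofuran-3-yl trifluoromethanesulfonate
Conditions: PhNTf2 (1.1 equiv), Et3N (1.5 equiv), CH2Cl2, 0 °C to rt
Reagents that add atoms: N-phenylbis(trifluoromethanesulfonimide), O=S(=O)(N(c1ccccc1)S(=O)(=O)C(F)(F)F)C(F)(F)F
Why: O-Triflation of the vinylogous acid as its ammonium salt; the triflimide does not sulfonylate the neutral secondary alcohol, and attack of that alcohol on the β-carbon would be a disfavoured 5-endo-trig closure.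

**Step 9**
Reactants: 15
Product: 16 4-ethenyl-3-[(3R,5R,6S,7R)-5-hydroxy-3,7,11-trimethyldodeca-1,10-dien-6-yl]furan-2(5H)-one
Conditions: tributyl(vinyl)stannane (1.2 equiv), Pd(PPh3)4 (5 mol%), LiCl (3 equiv), THF, 60 °C
Reagents that add atoms: tributyl(vinyl)stannane, CCCC[Sn](CCCC)(CCCC)C=C
Why: Stille coupling of the 4-trifloxybutenolide (fast oxidative addition to zerovalent palladium) with the vinylstannane under neutral conditions that tolerate the free alcohol gives the 4-vinylbutenolide.

**Step 10**
Reactants: 16
Product: 17 (4Z,6R,8R,9S)-8-hydroxy-6-methyl-9-[(2R)-6-methylhept-5-en-2-yl]-6,7,8,9-tetrahydrocycloocta[c]furan-1(3H)-one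
Conditions: second-generation Grubbs catalyst (5–10 mol%), toluene (2 mM), 80 °C
Reagents that add atoms: none
Why: Ring-closing metathesis of the two monosubstituted alkenes should close the eight-membered ring with a Z C4=C5 bond; the cis arrangement of the two chains on the C3a=C9a bond and the three stereocentres of the tether pre-organize the diene, and the tetrasubstituted and trisubstituted alkenes are inert.

**Step 11**
Reactants: 17
Product: 18 (4S,5S,6R,8R,9S)-8-hydroxy-6-methyl-9-[(2R)-6-methylhept-5-en-2-yl]-4,5-methano-4,5,6,7,8,9-hexahydrocycloocta[c]furan-1(3H)-one (cyclopropane cis-fused at C4–C5, its CH2 on the face of the C8 oxygen)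
Conditions: Me3S(O)I (2.5 equiv), NaH (2.4 equiv), DMSO, rt (ylide preformed); then 17, rt
Reagents that add atoms: trimethylsulfoxonium iodide, C[S+](C)(C)=O.[I-]
Why: Corey–Chaykovsky cyclopropanation by Michael-initiated ring closure: the sulfoxonium ylide adds 1,6 at C5 (C3a is fully substituted) and the dienolate closes at C4 with loss of DMSO, restoring the butenolide; the ring fusion is necessarily cis, the ylide should add anti to the adjacent C6 methyl group, and the electron-rich side-chain alkene does not react with a nucleophilic ylide.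

**Step 12**
Reactants: 18
Product: 19 (4S,5S,6R,8R,9S)-6-methyl-9-[(2R)-6-methylhept-5-en-2-yl]-1-oxo-4,5-methano-1,3,4,5,6,7,8,9-octahydrocycloocta[c]furan-8-yl acetate (CNP0018922.1)
Conditions: Ac2O, pyridine, DMAP (cat.), CH2Cl2, rt
Reagents that add atoms: acetic anhydride, CC(=O)OC(C)=O
Why: Acylation of the secondary alcohol under nucleophilic catalysis gives the target without touching any stereocentre.

**Compound list**

1 | (3R)-3,7-dimethylocta-1,6-diene | C=C[C@H](C)CCC=C(C)C | starting material
2 | tert-butyl prop-2-enoate | C=CC(=O)OC(C)(C)C | starting material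
3 | tert-butyl (2E,4R)-4,8-dimethylnona-2,7-dienoate | CC(C)(C)OC(=O)/C=C/[C@H](C)CCC=C(C)C | intermediate
4 | tert-butyl (3R,4R)-4,8-dimethyl-3-(4,4,5,5-tetramethyl-1,3,2-dioxaborolan-2-yl)non-7-enoate | CC(C)(C)OC(=O)C[C@@H](B1OC(C)(C)C(C)(C)O1)[C@H](C)CCC=C(C)C | intermediate
5 | (2E)-but-2-en-1-ol | C/C=C/CO | starting material
6 | (2E)-but-2-en-1-yl methyl carbonate | C/C=C/COC(=O)OC | intermediate
7 | lithium ethenyl[(3R,4R)-1-tert-butoxy-4,8-dimethyl-1-oxonon-7-en-3-yl](pinacolato)borate | [Li+].C=C[B-]1(OC(C)(C)C(C)(C)O1)[C@H](CC(=O)OC(C)(C)C)[C@H](C)CCC=C(C)C | intermediate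
8 | tert-butyl (3S,4R,6R)-6-methyl-3-[(2R)-6-methylhept-5-en-2-yl]-4-(4,4,5,5-tetramethyl-1,3,2-dioxaborolan-2-yl)oct-7-enoate | CC(C)(C)OC(=O)C[C@H]([C@H](C)CCC=C(C)C)[C@H](B1OC(C)(C)C(C)(C)O1)C[C@@H](C)C=C | intermediate
9 | tert-butyl (3R,4R,6R)-4-hydroxy-6-methyl-3-[(2R)-6-methylhept-5-en-2-yl]oct-7-enoate | CC(C)(C)OC(=O)C[C@H]([C@H](C)CCC=C(C)C)[C@H](O)C[C@@H](C)C=C | intermediate
10 | (4R,5R)-5-[(2R)-2-methylbut-3-en-1-yl]-4-[(2R)-6-methylhept-5-en-2-yl]oxolan-2-one | O=C1C[C@H]([C@H](C)CCC=C(C)C)[C@@H](C[C@@H](C)C=C)O1 | intermediate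
11 | 2-{[tert-butyl(dimethyl)silyl]oxy}-N-methoxy-N-methylacetamide | CON(C)C(=O)CO[Si](C)(C)C(C)(C)C | starting material
12 | (4S,5R)-3-({[tert-butyl(dimethyl)silyl]oxy}acetyl)-5-[(2R)-2-methylbut-3-en-1-yl]-4-[(2R)-6-methylhept-5-en-2-yl]oxolan-2-one (C3 epimers) | O=C1C(C(=O)CO[Si](C)(C)C(C)(C)C)[C@H]([C@H](C)CCC=C(C)C)[C@@H](C[C@@H](C)C=C)O1 | intermediate
13 | (4S,5R)-3-(hydroxyacetyl)-5-[(2R)-2-methylbut-3-en-1-yl]-4-[(2R)-6-methylhept-5-en-2-yl]oxolan-2-one (C3 epimers) | O=C1C(C(=O)CO)[C@H]([C@H](C)CCC=C(C)C)[C@@H](C[C@@H](C)C=C)O1 | intermediate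
14 | 4-hydroxy-3-[(3R,5R,6S,7R)-5-hydroxy-3,7,11-trimethyldodeca-1,10-dien-6-yl]furan-2(5H)-one | O=C1OCC(O)=C1[C@H]([C@H](C)CCC=C(C)C)[C@H](O)C[C@@H](C)C=C | intermediate
15 | 4-[(3R,5R,6S,7R)-5-hydroxy-3,7,11-trimethyldodeca-1,10-dien-6-yl]-5-oxo-2,5-dihydrofuran-3-yl trifluoromethanesulfonate | O=C1OCC(OS(=O)(=O)C(F)(F)F)=C1[C@H]([C@H](C)CCC=C(C)C)[C@H](O)C[C@@H](C)C=C | intermediate
16 | 4-ethenyl-3-[(3R,5R,6S,7R)-5-hydroxy-3,7,11-trimethyldodeca-1,10-dien-6-yl]furan-2(5H)-one | O=C1OCC(C=C)=C1[C@H]([C@H](C)CCC=C(C)C)[C@H](O)C[C@@H](C)C=C | intermediate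
17 | (4Z,6R,8R,9S)-8-hydroxy-6-methyl-9-[(2R)-6-methylhept-5-en-2-yl]-6,7,8,9-tetrahydrocycloocta[c]furan-1(3H)-one | O[C@@H]1C[C@@H](C)/C=C\C2=C(C(=O)OC2)[C@@H]1[C@H](C)CCC=C(C)C | intermediate
18 | (4S,5S,6R,8R,9S)-8-hydroxy-6-methyl-9-[(2R)-6-methylhept-5-en-2-yl]-4,5-methano-4,5,6,7,8,9-hexahydrocycloocta[c]furan-1(3H)-one | O[C@@H]1C[C@@H](C)[C@@H]2C[C@@H]2C2=C(C(=O)OC2)[C@@H]1[C@H](C)CCC=C(C)C | intermediate
19 | (4S,5S,6R,8R,9S)-6-methyl-9-[(2R)-6-methylhept-5-en-2-yl]-1-oxo-4,5-methano-1,3,4,5,6,7,8,9-octahydrocycloocta[c]furan-8-yl acetate (CNP0018922.1) | CC(=O)O[C@@H]1C[C@@H](C)[C@@H]2C[C@@H]2C2=C(C(=O)OC2)[C@@H]1[C@H](C)CCC=C(C)C | target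

**Step count and risks**

Total step count: 12. Longest linear sequence: 11 steps (1, 2, 4–12); step 3 is a one-step side branch.

Steps most likely to fail:

1. **Step 4.** The hindered, chiral migrating group may weaken the facial control at the boron-bearing carbon, and linear allylation or protodeboronation of the boronate complex may compete. The fallback sets out from 4 and returns at 8, making the two bonds in separate, reagent-controlled operations. Iridium-catalysed allylic alkylation of dimethyl malonate with 6 should give dimethyl 2-[(2S)-but-3-en-2-yl]propanedioate F1. Krapcho decarboxylation should give methyl (3R)-3-methylpent-4-enoate F2, LiAlH4 reduction (3R)-3-methylpent-4-en-1-ol F3, and acylation with 2,4,6-triisopropylbenzoyl chloride (3R)-3-methylpent-4-en-1-yl 2,4,6-tri(propan-2-yl)benzoate F4. Deprotonation with s-BuLi/(−)-sparteine should give [(1S,3R)-3-methyl-1-{[2,4,6-tri(propan-2-yl)benzoyl]oxy}pent-4-en-1-yl]lithium F5. This is borylated by 4 with retention to the lithium boronate complex F6, and 1,2-migration of the C9 group with inversion at the carbenoid carbon (lithiation–borylation homologation) should deliver 8.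

2. **Step 11.** The basic ylide may deprotonate the butenolide at C3 instead of adding, and the facial selectivity on the eight-membered ring may be low. The fallback sets out from 17 and returns at 18. 1,3-Dipolar cycloaddition of diazomethane (Et2O, rt) to the C4=C5 bond, with the CH2 terminus bonding to C5, should give the cis-fused Δ1-pyrazoline F7. Photolysis (350 nm) should then extrude nitrogen to the cyclopropane.

3. **Step 10.** Oligomerization may outrun the closure of the eight-membered ring, and the conjugated vinyl group may be a sluggish metathesis partner. The fallback sets out from 15 and returns at 17, bypassing step 9. An intramolecular Heck reaction (Pd(OAc)2, PPh3, Et3N, MeCN, 80 °C, high dilution) closes the ring 8-endo by bonding C3a to the terminal alkene carbon; β-hydride elimination toward C4 should give the conjugated diene. This fallback makes no new compound (F0).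

**Further compounds**

F1 | step 4 | dimethyl 2-[(2S)-but-3-en-2-yl]propanedioate | COC(=O)C(C(=O)OC)[C@@H](C)C=C
F2 | step 4 | methyl (3R)-3-methylpent-4-enoate | COC(=O)C[C@@H](C)C=C
F3 | step 4 | (3R)-3-methylpent-4-en-1-ol | OCC[C@@H](C)C=C
F4 | step 4 | (3R)-3-methylpent-4-en-1-yl 2,4,6-tri(propan-2-yl)benzoate | CC(C)c1cc(C(C)C)c(C(=O)OCC[C@@H](C)C=C)c(C(C)C)c1
F5 | step 4 | [(1S,3R)-3-methyl-1-{[2,4,6-tri(propan-2-yl)benzoyl]oxy}pent-4-en-1-yl]lithium | [Li][C@H](OC(=O)c1c(C(C)C)cc(C(C)C)cc1C(C)C)C[C@@H](C)C=C
F6 | step 4 | lithium boronate complex of F5 with 4 | [Li+].CC(C)c1cc(C(C)C)c(C(=O)O[C@H](C[C@@H](C)C=C)[B-]2(OC(C)(C)C(C)(C)O2)[C@H](CC(=O)OC(C)(C)C)[C@H](C)CCC=C(C)C)c(C(C)C)c1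
F0 | step 10 | none | none
F7 | step 11 | cis-fused Δ1-pyrazoline of 17 (C5–CH2–N=N–C4) | O[C@@H]1C[C@@H](C)[C@@H]2CN=N[C@@H]2C2=C(C(=O)OC2)[C@@H]1[C@H](C)CCC=C(C)C
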